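**Remark (assumption).** Isoplagilin has no stereogenic centre, and its biaryl axis is flanked by only one OH and one CH2, so it rotates freely; "single enantiomer" is therefore read as the single constitution drawn. Compounds 1, 2, 6 and 7 are taken as catalogue chemicals.

**Locants used throughout** (biphenyl numbering of the target 12):
- Ring A: C1 (biaryl carbon), C2–OH, C3–OH, C5–CH2CH2Ar.
- Ring B: C1′ (biaryl carbon), C2′–CH2CH2Ar, C4′–OH, C5′–OH.
- Rings C and D are the two 3-methoxyphenyl rings.

## The problem

Isoplagilin (12) is an open-chain bis-bibenzyl: two copies of 4-[2-(3-methoxyphenyl)ethyl]benzene-1,2-diol held together by one aryl–aryl bond. There is no ring to close and no stereocentre to set. The difficulty is the connectivity. The bond joins two different positions of the same monomer: C1 of ring A is ortho to the hydroxyl at C2 and meta to the chain at C5, whereas C1′ of ring B is ortho to the chain at C2′ and para to the hydroxyl at C4′. Dimerising a single species therefore gives a symmetrical biaryl, not this one.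

Four catechol hydroxyls must end free beside two anisole methyl ethers, so a global demethylation is excluded. Rings C and D are not spectators. Their carbon para to OMe and ortho to the chain is about as reactive toward electrophiles as C1′ of a catechol diether, so an assembled monomer cannot be halogenated selectively. In ring B that carbon sits two atoms from C1′, so oxidising ring B invites closure to a 9,10-dihydrophenanthrene. The product is an air-sensitive bis-catechol, and an o-quinone on ring B would be trapped by the C2 hydroxyl to give a dibenzofuran. The last operations must therefore be reductive or neutral.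

The feature that opens the route is this. C1 is the only free carbon ortho or para to the oxygen on C2 (the para carbon C5 carries the chain, the other ortho carbon C3 carries oxygen). C1′ is the innately most nucleophilic carbon of a 4-alkylcatechol diether (para to the oxygen on C4′, ortho to the alkyl group). The C1–C1′ bond thus joins the radical carbon of a para-alkylated phenol to the nucleophilic carbon of a dialkoxyarene, which is the polarity of a phenol–arene dehydrogenative cross-coupling. In addition, a free OH at C2 beside OMe at C3 (a guaiacol) is the one methyl ether that can later be removed by oxidation without touching the anisoles.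

## Retrosynthesis

**12 ⇒ 11.** The two O–CH2Ph bonds on ring B are cut. Benzyl is chosen because hydrogenolysis is neutral and reducing, leaves aryl methyl ethers alone and keeps oxidants away from the tetraphenol. The forward step only has to be a clean hydrogenolysis.

**11 ⇒ 9 (through o-quinone 10).** The O–CH3 bond at C3 of ring A is cut. A methyl group here is what makes the phenol partner a 4-alkylguaiacol, the phenol class that is easiest to oxidise and best behaved in anodic cross-coupling, and it comes from a vanillin derivative. A third benzyl ether would need a less accessible aldehyde and would place a benzylic C–H next to the phenoxyl oxygen. The forward reaction must deliver oxygen to the methoxy-bearing ortho carbon C3 and not to the aryl-bearing C1, and quinone 10 must be reduced before it can tautomerise.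

**9 ⇒ 5 + 8 (key disconnection).** The C1–C1′ bond is cut between two C–H carbons. The neighbouring cuts through the CH2–CH2 chains leave the biaryl problem unsolved, and a cut to halide plus boronate forces each half to be built around a halogen. This cut gives the same monomer in two protection states: phenol 5 (one free OH, one OMe) and bis-benzyl ether 8 (no free OH). A C45 biaryl falls to a C16 and a C29 bibenzyl that carry no halogen or metal and are made in two steps and one step. The forward reaction must oxidise only 5, bond it only at C1, use only C1′ of 8 and leave rings C and D alone.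

**5 ⇒ 4 ⇒ 1 + 2 (through ylide 3).** The benzylic C–C bond is cut as a C=C bond (Wittig reaction of O-benzylvanillin 2). The benzyl ether keeps the phenol out of the Wittig step. One hydrogenation then saturates the alkene and frees the phenol, so the protecting group costs no step.

**8 ⇒ 6 + 7.** The CH2–CH2 bond is cut between a benzylic chloride and a benzylic Grignard reagent. Against the Wittig alternative, this sp3–sp3 coupling reaches 8 in one step and avoids an alkene reduction that would have to spare two benzyl ethers.

## Roads not taken

**Alternative 1:** (the obvious one) The same C1–C1′ bond is cut to a boronate and a bromide. The forward key step would be a Suzuki–Miyaura coupling of ring-A pinacol boronate A1 with ring-B bromide A2 (catechols masked, for instance as MOM ethers) to give biaryl A3, followed by acid deprotection. The halogens cannot be introduced on finished monomers, because rings C and D compete with C1′ and C1. Each half must therefore be built from a pre-brominated aldehyde, with an alkene reduction that spares C–Br and then a borylation. This costs roughly twice as many steps, and the halogen and boron carry only positional information that the oxygen pattern of 5 and 8 already contains.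

**Alternative 2:** The C1–C1′ bond is cut to two molecules of the unprotected catechol A4. The forward key step would be a protecting-group-free oxidative dimerisation, in which half of A4 is oxidised to o-quinone A5 and the rest adds to it. The innate polarity is wrong. The most nucleophilic carbon of A4 and the preferred 1,4-acceptor carbon of A5 are the same carbon (para to OH, ortho to the chain), so the symmetrical biaryl A6 and C–O coupled products are expected. Any biaryl catechol formed is also more easily oxidised than A4 and can cyclise to a dibenzofuran. The chosen plan keeps the C–H/C–H logic but assigns the two roles by protection state.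

**Alternative 3:** Both chain C–C bonds are cut first (two-directional plan). A perbenzylated biaryl dialdehyde A7 would undergo double Wittig reaction with ylide 3 to give bis-stilbene A8, and one hydrogenation would saturate both alkenes and remove all benzyl groups. The end game is attractive and rings C and D arrive after the biaryl bond. However, A7 contains two electron-poor rings that cannot be joined oxidatively, so it again needs a halide/boronate union of two differently brominated aldehydes. One Wittig reaction must also occur at a formyl group ortho to the biaryl axis. The route is longer and its hardest bond is still made the conventional way.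

Key step: step 4

## Route

Step 1
Reactants: 1 (3-methoxybenzyl)triphenylphosphonium chloride; 2 4-(benzyloxy)-3-methoxybenzaldehyde (O-benzylvanillin)
Product: 4 1-(benzyloxy)-2-methoxy-4-[2-(3-methoxyphenyl)ethenyl]benzene (E/Z mixture), via (3-methoxybenzylidene)triphenylphosphorane 3 (not isolated)
Conditions: KOt-Bu (1.1 equiv), THF, 0 °C to rt
Reagents that add atoms: none
Why: Wittig olefination of an aryl aldehyde with a semistabilised benzylic ylide; the alkene geometry is irrelevant because the double bond is saturated in step 2, and the benzyl ether keeps the phenol from quenching the ylide.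

Step 2
Reactants: 4 1-(benzyloxy)-2-methoxy-4-[2-(3-methoxyphenyl)ethenyl]benzene
Product: 5 2-methoxy-4-[2-(3-methoxyphenyl)ethyl]phenol
Conditions: H2 (1 atm), 10% Pd/C, EtOAc/EtOH, rt
Reagents that add atoms: none
Why: Catalytic hydrogenation over Pd/C should saturate the stilbene and hydrogenolyse the O-benzyl group in one operation, freeing the phenol para to the chain; aryl methyl ethers and the arene rings are inert under these conditions.

Step 3
Reactants: 6 3,4-bis(benzyloxy)benzyl chloride; 7 3-methoxybenzylmagnesium chloride (THF solution)
Product: 8 1,2-bis(benzyloxy)-4-[2-(3-methoxyphenyl)ethyl]benzene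
Conditions: Li2CuCl4 (3 mol %), THF, –20 °C to rt, slow addition of 7 (1.3 equiv)
Reagents that add atoms: none
Why: Copper-catalysed Kumada-type sp3–sp3 cross-coupling of a benzylic chloride with a benzylic Grignard reagent should give the bibenzyl directly with no alkene stage, so no reduction endangers the benzyl ethers; slow addition at low temperature limits halogen–magnesium exchange and homocoupling.

Step 4
Reactants: 5 2-methoxy-4-[2-(3-methoxyphenyl)ethyl]phenol; 8 1,2-bis(benzyloxy)-4-[2-(3-methoxyphenyl)ethyl]benzene
Product: 9 4′,5′-bis(benzyloxy)-3-methoxy-2′,5-bis[2-(3-methoxyphenyl)ethyl]-[1,1′-biphenyl]-2-ol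
Conditions: boron-doped diamond anode, Ni cathode, undivided cell; 8 (3 equiv), Bu3MeN+ MeOSO3– (0.1 M), HFIP/MeOH (82:18), 50 °C, 2.8 mA cm–2, 2.0 F per mol of 5
Reagents that add atoms: none
Why: Anodic dehydrogenative phenol–arene cross-coupling, whose closest known type is the coupling of 4-alkyl-2-methoxyphenols with alkoxyarenes at boron-doped diamond in HFIP. Only 5 has an O–H, and as a 4-alkylguaiacol it is the most easily oxidised species in the cell, so it alone should be converted (proton-coupled) into the HFIP-solvated phenoxyl radical, whose spin sits on C1, C3 and C5; C3 carries OMe and C5 the chain, so C1 is the only carbon that can bond and rearomatise. The radical is intercepted by arene 8 at C1′, the carbon para to one benzyloxy group and ortho to the alkyl chain, which is the site at which 4-alkylcatechol diethers are substituted by electrophiles; the cyclohexadienyl radical then loses a second electron and a proton and tautomerises to 9, while protons are reduced to H2 at the cathode. No ring is closed and no stereocentre is formed; the new axis has two ortho substituents only and rotates freely. Cross- over homo-coupling is to be secured by the threefold excess of 8 and by the HFIP/MeOH medium. Preference for ring B over the anisole rings C and D is expected from its two oxygen donors and lower oxidation potential, which favour it in the charge-transfer-like bond-forming step. Intramolecular closure is excluded on the phenol side because C1 is meta to the chain and cannot reach its own distal ring, and ring B is not oxidised while 5 is present. Over-oxidation of 9 is limited because its phenol is flanked by two ortho substituents and the charge is stopped at 2 F per mol of 5.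

Step 5
Reactants: 9 4′,5′-bis(benzyloxy)-3-methoxy-2′,5-bis[2-(3-methoxyphenyl)ethyl]-[1,1′-biphenyl]-2-ol
Product: 11 4′,5′-bis(benzyloxy)-2′,5-bis[2-(3-methoxyphenyl)ethyl]-[1,1′-biphenyl]-2,3-diol, via biaryl o-quinone 10 (not isolated)
Conditions: IBX (1.2 equiv), DMF, rt, dark; then aq. Na2S2O4, EtOAc, rt
Reagents that add atoms: 2-iodoxybenzoic acid (IBX), O=C1OI(=O)(O)c2ccccc12 (supplies the oxygen that ends on C3)
Why: Phenol-directed oxidative O-demethylation of a 2-methoxyphenol: the phenol binds iodine(V), oxygen is passed intramolecularly to the methoxy-bearing ortho carbon C3 (the more electron-rich of the two ortho carbons), methanol is expelled to give o-quinone 10, and dithionite reduces it at once to the catechol. Only ring A has a free OH, so the benzyl ethers of ring B and the anisole methyl ethers, which cannot bind iodine, should be untouched.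

Step 6
Reactants: 11 4′,5′-bis(benzyloxy)-2′,5-bis[2-(3-methoxyphenyl)ethyl]-[1,1′-biphenyl]-2,3-diol
Product: 12 isoplagilin, 2′,5-bis[2-(3-methoxyphenyl)ethyl]-[1,1′-biphenyl]-2,3,4′,5′-tetrol
Conditions: H2 (1 atm), 10% Pd/C, EtOAc/MeOH, rt; filtration and concentration under Ar
Reagents that add atoms: none
Why: Hydrogenolysis of the two aryl benzyl ethers under neutral, reducing conditions should release the second catechol without touching the aryl methyl ethers; the hydrogen atmosphere protects the air-sensitive tetraphenol until it is isolated under argon.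

## Compound list

1 | (3-methoxybenzyl)triphenylphosphonium chloride | COc1cccc(C[P+](c2ccccc2)(c2ccccc2)c2ccccc2)c1.[Cl-] | starting material
2 | 4-(benzyloxy)-3-methoxybenzaldehyde | COc1cc(C=O)ccc1OCc1ccccc1 | starting material
3 | (3-methoxybenzylidene)triphenylphosphorane | COc1cccc(C=P(c2ccccc2)(c2ccccc2)c2ccccc2)c1 | intermediate
4 | 1-(benzyloxy)-2-methoxy-4-[2-(3-methoxyphenyl)ethenyl]benzene (E/Z mixture, geometry not defined and erased in step 2) | COc1cccc(C=Cc2ccc(OCc3ccccc3)c(OC)c2)c1 | intermediate
5 | 2-methoxy-4-[2-(3-methoxyphenyl)ethyl]phenol | COc1cccc(CCc2ccc(O)c(OC)c2)c1 | intermediate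
6 | 3,4-bis(benzyloxy)benzyl chloride | ClCc1ccc(OCc2ccccc2)c(OCc2ccccc2)c1 | starting material
7 | 3-methoxybenzylmagnesium chloride | COc1cccc(C[Mg]Cl)c1 | starting material
8 | 1,2-bis(benzyloxy)-4-[2-(3-methoxyphenyl)ethyl]benzene | COc1cccc(CCc2ccc(OCc3ccccc3)c(OCc3ccccc3)c2)c1 | intermediate
9 | 4′,5′-bis(benzyloxy)-3-methoxy-2′,5-bis[2-(3-methoxyphenyl)ethyl]-[1,1′-biphenyl]-2-ol (achiral) | COc1cccc(CCc2cc(OC)c(O)c(-c3cc(OCc4ccccc4)c(OCc4ccccc4)cc3CCc3cccc(OC)c3)c2)c1 | intermediate
10 | 3-{4,5-bis(benzyloxy)-2-[2-(3-methoxyphenyl)ethyl]phenyl}-5-[2-(3-methoxyphenyl)ethyl]cyclohexa-3,5-diene-1,2-dione | COc1cccc(CCC2=CC(=O)C(=O)C(-c3cc(OCc4ccccc4)c(OCc4ccccc4)cc3CCc3cccc(OC)c3)=C2)c1 | intermediate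
11 | 4′,5′-bis(benzyloxy)-2′,5-bis[2-(3-methoxyphenyl)ethyl]-[1,1′-biphenyl]-2,3-diol | COc1cccc(CCc2cc(O)c(O)c(-c3cc(OCc4ccccc4)c(OCc4ccccc4)cc3CCc3cccc(OC)c3)c2)c1 | intermediate
12 | isoplagilin, 2′,5-bis[2-(3-methoxyphenyl)ethyl]-[1,1′-biphenyl]-2,3,4′,5′-tetrol (achiral) | COc1cccc(CCc2cc(O)c(O)c(-c3cc(O)c(O)cc3CCc3cccc(OC)c3)c2)c1 | target

## Step count and risk

Total step count: 6. Longest linear sequence: 5 (steps 1, 2, 4, 5, 6); step 3 is the one-step branch to 8.

**Step 4 (key step).** The most likely failure is loss of chemoselectivity among the electron-rich rings: the oxidised phenol may bond to the anisole rings C and D instead of C1′. Homocoupling of 5 may also compete. Once 5 is depleted, ring B of 8 may be oxidised and close onto its own distal ring.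

Fallback (sets out from 5 and, with 1, from a second aldehyde; returns at 9). Amine-catalysed ortho-bromination of 5 (NBS, cat. i-Pr2NH, CH2Cl2, 0 °C) should give 2-bromo-6-methoxy-4-[2-(3-methoxyphenyl)ethyl]phenol F1, because the free phenol directs and outpaces the anisole ring. The ring-B partner is built with its halogen already in place. 3,4-Bis(benzyloxy)benzaldehyde F2 is brominated (Br2, AcOH) to 4,5-bis(benzyloxy)-2-bromobenzaldehyde F3. Wittig reaction with ylide 3 gives 1,2-bis(benzyloxy)-4-bromo-5-[2-(3-methoxyphenyl)ethenyl]benzene F4. Diimide reduction (TsNHNH2, NaOAc, DME/H2O, reflux) spares C–Br and the benzyl ethers and gives 1,2-bis(benzyloxy)-4-bromo-5-[2-(3-methoxyphenyl)ethyl]benzene F5. Miyaura borylation (B2pin2, Pd(dppf)Cl2, KOAc) gives 2-{4,5-bis(benzyloxy)-2-[2-(3-methoxyphenyl)ethyl]phenyl}-4,4,5,5-tetramethyl-1,3,2-dioxaborolane F6. Suzuki–Miyaura coupling of F1 with F6 (Pd(OAc)2/SPhos, K3PO4, toluene/H2O) rejoins the route at 9.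

**Step 5.** Oxygen may be delivered to the aryl-bearing ortho carbon C1 (dearomatisation to an o-quinol instead of demethylation). The 5-alkyl-o-quinone 10 may also tautomerise to a quinone methide before it is reduced.

Fallback (removes the methyl ether from the plan; sets out from 1 and 8; returns at 12). 3-(Benzyloxy)-4-hydroxybenzaldehyde F7 is treated with 2.2 equiv of ylide 3 to give 2-(benzyloxy)-4-[2-(3-methoxyphenyl)ethenyl]phenol F8. Diimide reduction gives 2-(benzyloxy)-4-[2-(3-methoxyphenyl)ethyl]phenol F9. Anodic cross-coupling of F9 with 8 under the conditions of step 4 should give 3,4′,5′-tris(benzyloxy)-2′,5-bis[2-(3-methoxyphenyl)ethyl]-[1,1′-biphenyl]-2-ol F10. A single hydrogenolysis (H2, Pd/C) then gives 12 directly, with no oxidation after the biaryl bond is made.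

**Step 3.** Halogen–magnesium exchange or electron transfer between the two benzylic partners may scramble them into symmetrical bibenzyls that are hard to separate from 8.

Fallback (sets out from 1 and F2; returns at 8). Wittig reaction of ylide 3 with 3,4-bis(benzyloxy)benzaldehyde F2 gives 1,2-bis(benzyloxy)-4-[2-(3-methoxyphenyl)ethenyl]benzene F11. Diimide reduction (TsNHNH2, NaOAc) saturates the alkene without cleaving the benzyl ethers and gives 8.

## Further compounds

F1 | step 4 | 2-bromo-6-methoxy-4-[2-(3-methoxyphenyl)ethyl]phenol | COc1cccc(CCc2cc(Br)c(O)c(OC)c2)c1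
F2 | step 4 | 3,4-bis(benzyloxy)benzaldehyde | O=Cc1ccc(OCc2ccccc2)c(OCc2ccccc2)c1
F3 | step 4 | 4,5-bis(benzyloxy)-2-bromobenzaldehyde | O=Cc1cc(OCc2ccccc2)c(OCc2ccccc2)cc1Br
F4 | step 4 | 1,2-bis(benzyloxy)-4-bromo-5-[2-(3-methoxyphenyl)ethenyl]benzene (E/Z mixture) | COc1cccc(C=Cc2cc(OCc3ccccc3)c(OCc3ccccc3)cc2Br)c1
F5 | step 4 | 1,2-bis(benzyloxy)-4-bromo-5-[2-(3-methoxyphenyl)ethyl]benzene | COc1cccc(CCc2cc(OCc3ccccc3)c(OCc3ccccc3)cc2Br)c1
F6 | step 4 | 2-{4,5-bis(benzyloxy)-2-[2-(3-methoxyphenyl)ethyl]phenyl}-4,4,5,5-tetramethyl-1,3,2-dioxaborolane | COc1cccc(CCc2cc(OCc3ccccc3)c(OCc3ccccc3)cc2B2OC(C)(C)C(C)(C)O2)c1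
F7 | step 5 | 3-(benzyloxy)-4-hydroxybenzaldehyde | O=Cc1ccc(O)c(OCc2ccccc2)c1
F8 | step 5 | 2-(benzyloxy)-4-[2-(3-methoxyphenyl)ethenyl]phenol (E/Z mixture) | COc1cccc(C=Cc2ccc(O)c(OCc3ccccc3)c2)c1
F9 | step 5 | 2-(benzyloxy)-4-[2-(3-methoxyphenyl)ethyl]phenol | COc1cccc(CCc2ccc(O)c(OCc3ccccc3)c2)c1
F10 | step 5 | 3,4′,5′-tris(benzyloxy)-2′,5-bis[2-(3-methoxyphenyl)ethyl]-[1,1′-biphenyl]-2-ol | COc1cccc(CCc2cc(OCc3ccccc3)c(O)c(-c3cc(OCc4ccccc4)c(OCc4ccccc4)cc3CCc3cccc(OC)c3)c2)c1
F11 | step 3 | 1,2-bis(benzyloxy)-4-[2-(3-methoxyphenyl)ethenyl]benzene (E/Z mixture) | COc1cccc(C=Cc2ccc(OCc3ccccc3)c(OCc3ccccc3)c2)c1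
A1 | alternative 1 | 2-{2,3-bis(methoxymethoxy)-5-[2-(3-methoxyphenyl)ethyl]phenyl}-4,4,5,5-tetramethyl-1,3,2-dioxaborolane | COCOc1cc(CCc2cccc(OC)c2)cc(B2OC(C)(C)C(C)(C)O2)c1OCOC
A2 | alternative 1 | 1-bromo-4,5-bis(methoxymethoxy)-2-[2-(3-methoxyphenyl)ethyl]benzene | COCOc1cc(Br)c(CCc2cccc(OC)c2)cc1OCOC
A3 | alternative 1 | 2,3,4′,5′-tetrakis(methoxymethoxy)-2′,5-bis[2-(3-methoxyphenyl)ethyl]-1,1′-biphenyl | COCOc1cc(CCc2cccc(OC)c2)cc(-c2cc(OCOC)c(OCOC)cc2CCc2cccc(OC)c2)c1OCOC
A4 | alternative 2 | 4-[2-(3-methoxyphenyl)ethyl]benzene-1,2-diol | COc1cccc(CCc2ccc(O)c(O)c2)c1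
A5 | alternative 2 | 4-[2-(3-methoxyphenyl)ethyl]cyclohexa-3,5-diene-1,2-dione | COc1cccc(CCC2=CC(=O)C(=O)C=C2)c1
A6 | alternative 2 | 6,6′-bis[2-(3-methoxyphenyl)ethyl]-[1,1′-biphenyl]-3,3′,4,4′-tetrol | COc1cccc(CCc2cc(O)c(O)cc2-c2cc(O)c(O)cc2CCc2cccc(OC)c2)c1
A7 | alternative 3 | 2,3,4′,5′-tetrakis(benzyloxy)-[1,1′-biphenyl]-2′,5-dicarbaldehyde | O=Cc1cc(OCc2ccccc2)c(OCc2ccccc2)c(-c2cc(OCc3ccccc3)c(OCc3ccccc3)cc2C=O)c1
A8 | alternative 3 | 2,3,4′,5′-tetrakis(benzyloxy)-2′,5-bis[2-(3-methoxyphenyl)ethenyl]-1,1′-biphenyl (E/Z mixtures) | COc1cccc(C=Cc2cc(OCc3ccccc3)c(OCc3ccccc3)c(-c3cc(OCc4ccccc4)c(OCc4ccccc4)cc3C=Cc3cccc(OC)c3)c2)c1
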